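**Plan**
- Retrosynthesis: the N–OMe and C4–O groups are late adjustments of a pyridin-3-ol. The bonds C8a–C4a and C3–C4 are cut together, opening the pyridine ring and the carbocycle to a 5-alkoxyoxazole. The oxazole is cut to an acid and an O-benzylserine ester, and the C5–octyl bond is cut last.
- Enabling feature: the C3 oxygen next to the C2 hydroxymethyl group is what a 4-(alkoxymethyl)-5-alkoxyoxazole delivers (oxazole O becomes the C3 oxygen, oxazole C4 becomes C2). C8a maps onto oxazole C2, which carries the chain C8–C7–C6–C5 to a vinyl group whose carbons become C4a and C4.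
- Forward: the chain is built by cross-metathesis and SN2′ octylation, and the oxazole is closed from the serine amide. One thermal step then forms the carbocycle (C4a–C8a) and the pyridine ring (C3–C4) together. C4 is oxygenated via the iodide, and the N-oxide is formed and methylated on oxygen.
- Stereochemistry: C5 is the only stereocentre. It is set by ligand-controlled copper-catalysed allylic alkylation and carried through unchanged.

Key step: step 6

Assumption: (R,R)-Taniaphos is taken to deliver the alkyl group to the alkene face that gives the (R) centre here, by analogy with its sense on simple (E)-allylic bromides (recalled, to be verified); if a rotation or derivative check shows the opposite, the (S,S) ligand is used in the same step.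

**Route**

Step 1
Reactants: 1 methyl hex-5-enoate; 2 (E)-1,4-dibromobut-2-ene
Product: 3 methyl (E)-7-bromohept-5-enoate
Conditions: second-generation Hoveyda–Grubbs catalyst (H2IMes)Cl2Ru(=CH-C6H4-2-OiPr) (2 mol%), 2 (3 equiv), CH2Cl2, 40 °C
Reagents that add atoms: none
Why: Olefin cross-metathesis of a terminal alkene with an excess of the symmetrical allylic dibromide should give the E-allylic bromide, the excess partner suppressing homodimerisation of 1.

Step 2
Reactants: 3 methyl (E)-7-bromohept-5-enoate; 4 octylmagnesium bromide
Product: 5 methyl (5R)-5-ethenyltridecanoate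
Conditions: CuBr·SMe2 (5 mol%), (R,R)-Taniaphos (C43H39FeNP2, 1-[α-(dimethylamino)-2-(diphenylphosphino)benzyl]-2-(diphenylphosphino)ferrocene, 6 mol%), CH2Cl2, −75 °C, slow addition of 4 (1.2 equiv, Et2O)
Reagents that add atoms: none
Why: Copper-catalysed asymmetric allylic alkylation (SN2′) of the primary allylic bromide by the Grignard reagent should put the octyl group on C5 and move the alkene to the chain end, the Taniaphos-bound copper choosing the alkene face and so setting the (R) centre, while the remote ester is inert at −75 °C.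

Step 3
Reactants: 5 methyl (5R)-5-ethenyltridecanoate
Product: 6 (5R)-5-ethenyltridecanoic acid
Conditions: LiOH·H2O, THF/MeOH/H2O, rt; then 1 M HCl
Reagents that add atoms: lithium hydroxide, [Li+].[OH-]
Why: Saponification (BAc2 ester hydrolysis) touches neither the alkene nor the C5 centre, which is not alpha to the carbonyl.

Step 4
Reactants: 6 (5R)-5-ethenyltridecanoic acid; 7 methyl O-benzyl-L-serinate hydrochloride
Product: 8 methyl (2S)-3-(benzyloxy)-2-{[(5R)-5-ethenyltridecanoyl]amino}propanoate
Conditions: EDC·HCl, HOBt, iPr2NEt, CH2Cl2, 0 °C to rt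
Reagents that add atoms: none
Why: Carbodiimide/HOBt amide coupling joins the acid to the amine freed from its hydrochloride; the serine configuration is immaterial (the racemate serves equally) because that carbon becomes sp2 in step 5.

Step 5
Reactants: 8 methyl (2S)-3-(benzyloxy)-2-{[(5R)-5-ethenyltridecanoyl]amino}propanoate
Product: 9 4-[(benzyloxy)methyl]-2-[(4R)-4-ethenyldodecyl]-5-methoxy-1,3-oxazole
Conditions: PPh3, I2, Et3N, CH2Cl2, 0 °C to rt; chromatography on Et3N-deactivated silica
Reagents that add atoms: none
Why: Robinson–Gabriel-type cyclodehydration of an α-acylamino ester with Ph3P/I2/Et3N should close the 5-methoxyoxazole under mild, non-acidic conditions that the benzyl ether, the alkene and the acid-sensitive product tolerate.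

Step 6
Reactants: 9 4-[(benzyloxy)methyl]-2-[(4R)-4-ethenyldodecyl]-5-methoxy-1,3-oxazole
Product: 12 (5R)-2-[(benzyloxy)methyl]-5-octyl-5,6,7,8-tetrahydroquinolin-3-ol, via oxygen-bridged cycloadduct 10 (not isolated), via ring-opened hemiketal 11 (not isolated)
Conditions: 1,2-dichlorobenzene (0.02 M, degassed), 180 °C, sealed tube
Reagents that add atoms: none
Why: On heating, the electron-rich 5-methoxyoxazole should act as a 2-azadiene across its C2 and C5 and add to the tethered vinyl group in an intramolecular hetero-Diels–Alder (Kondrat'eva) reaction, forming C8a–C4a and C3–C4 and giving the oxygen-bridged adduct 10. The C8a–O bridge bond then opens with loss of the C4a hydrogen to hemiketal 11, which expels methanol across C3–C4 and reaches the aromatic pyridin-3-ol without an oxidant; the closest known reactions are the alkoxyoxazole–dienophile route to pyridoxine and thermal intramolecular oxazole–olefin cycloadditions. The carbocycle closes by a formal 6-exo attack of oxazole C2 (the future C8a) on the internal alkene carbon, a type 1 intramolecular Diels–Alder in the fused mode with a four-atom tether, and the pyridine ring closes as the six-membered [4+2] ring. No new stereocentre remains, since C8a, C4a and C3 all end up sp2, and the C5 centre beside the alkene is not enolisable and takes no part. The step needs regioselectivity (alkene CH to C8a, alkene CH2 to C3), which the short tether enforces because the bridged alternative is too strained, and it needs cycloaddition to outrun thermal decay of the oxazole, which the entropic help of the tether and high dilution in an inert solvent are expected to secure.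

Step 7
Reactants: 12 (5R)-2-[(benzyloxy)methyl]-5-octyl-5,6,7,8-tetrahydroquinolin-3-ol
Product: 13 (5R)-2-[(benzyloxy)methyl]-4-iodo-5-octyl-5,6,7,8-tetrahydroquinolin-3-ol
Conditions: I2, K2CO3, THF/H2O, rt
Reagents that add atoms: iodine, II
Why: Electrophilic aromatic iodination of the pyridin-3-olate should occur ortho to the oxygen at C4, the only ring position still bearing hydrogen.

Step 8
Reactants: 13 (5R)-2-[(benzyloxy)methyl]-4-iodo-5-octyl-5,6,7,8-tetrahydroquinolin-3-ol
Product: 14 (5R)-2-[(benzyloxy)methyl]-4-iodo-3-methoxy-5-octyl-5,6,7,8-tetrahydroquinoline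
Conditions: MeI, K2CO3, DMF, rt
Reagents that add atoms: iodomethane, CI
Why: Williamson O-methylation of the pyridinol should prevail over N-methylation because the nitrogen is flanked by substituents at C2 and C8a and deactivated by the 4-iodo group.

Step 9
Reactants: 14 (5R)-2-[(benzyloxy)methyl]-4-iodo-3-methoxy-5-octyl-5,6,7,8-tetrahydroquinoline
Product: 15 (5R)-4-(benzyloxy)-2-[(benzyloxy)methyl]-3-methoxy-5-octyl-5,6,7,8-tetrahydroquinoline
Conditions: CuI (10 mol%), 3,4,7,8-tetramethyl-1,10-phenanthroline (20 mol%), Cs2CO3, BnOH (3 equiv), toluene, 110 °C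
Reagents that add atoms: benzyl alcohol, OCc1ccccc1
Why: Ullmann-type copper-catalysed C–O coupling of an aryl iodide with a primary alcohol is favoured here by the electron-poor 4-pyridyl iodide, and the phenanthroline ligand is the one suited to ortho-substituted iodides.

Step 10
Reactants: 15 (5R)-4-(benzyloxy)-2-[(benzyloxy)methyl]-3-methoxy-5-octyl-5,6,7,8-tetrahydroquinoline
Product: 16 (5R)-4-(benzyloxy)-2-[(benzyloxy)methyl]-3-methoxy-5-octyl-5,6,7,8-tetrahydroquinoline 1-oxide
Conditions: mCPBA, CH2Cl2, 0 °C to rt
Reagents that add atoms: 3-chloroperbenzoic acid, OOC(=O)c1cccc(Cl)c1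
Why: Peracid N-oxidation of an electron-rich 4-alkoxypyridine is routine, and no alkene or other oxidisable group remains to compete.

Step 11
Reactants: 16 (5R)-4-(benzyloxy)-2-[(benzyloxy)methyl]-3-methoxy-5-octyl-5,6,7,8-tetrahydroquinoline 1-oxide
Product: 17 (5R)-1-hydroxy-2-(hydroxymethyl)-3-methoxy-5-octyl-5,6,7,8-tetrahydroquinolin-4(1H)-one
Conditions: BCl3 (5 equiv), pentamethylbenzene (6 equiv), CH2Cl2, −78 to −20 °C; MeOH quench
Reagents that add atoms: none
Why: Lewis-acid benzyl ether cleavage with BCl3 and pentamethylbenzene as cation scavenger should remove both benzyl groups at low temperature while sparing the aryl methyl ether and the N–O bond, the freed 4-hydroxypyridine N-oxide resting as its 1-hydroxy-4-pyridone tautomer.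

Step 12
Reactants: 17 (5R)-1-hydroxy-2-(hydroxymethyl)-3-methoxy-5-octyl-5,6,7,8-tetrahydroquinolin-4(1H)-one
Product: 18 (5R)-2-(hydroxymethyl)-1,3-dimethoxy-5-octyl-5,6,7,8-tetrahydroquinolin-4(1H)-one
Conditions: MeI (1.1 equiv), K2CO3, DMF, rt
Reagents that add atoms: iodomethane, CI
Why: Williamson-type O-alkylation of the cyclic hydroxamic acid, whose N–OH is far more acidic than the primary alcohol, should put the methyl on the N-oxygen, the usual course for 1-hydroxy-4-pyridones because it keeps the vinylogous amide.

**Compound list**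
1 | methyl hex-5-enoate | C=CCCCC(=O)OC | starting material
2 | (E)-1,4-dibromobut-2-ene | BrC/C=C/CBr | starting material
3 | methyl (E)-7-bromohept-5-enoate | COC(=O)CCC/C=C/CBr | intermediate
4 | octylmagnesium bromide | CCCCCCCC[Mg]Br | starting material
5 | methyl (5R)-5-ethenyltridecanoate | CCCCCCCC[C@@H](C=C)CCCC(=O)OC | intermediate
6 | (5R)-5-ethenyltridecanoic acid | CCCCCCCC[C@@H](C=C)CCCC(=O)O | intermediate
7 | methyl O-benzyl-L-serinate hydrochloride | Cl.N[C@@H](COCc1ccccc1)C(=O)OC | starting material
8 | methyl (2S)-3-(benzyloxy)-2-{[(5R)-5-ethenyltridecanoyl]amino}propanoate | CCCCCCCC[C@@H](C=C)CCCC(=O)N[C@@H](COCc1ccccc1)C(=O)OC | intermediate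
9 | 4-[(benzyloxy)methyl]-2-[(4R)-4-ethenyldodecyl]-5-methoxy-1,3-oxazole | CCCCCCCC[C@@H](C=C)CCCc1nc(COCc2ccccc2)c(OC)o1 | intermediate
10 | oxygen-bridged cycloadduct (7-oxa-2-azabicyclo[2.2.1]hept-2-ene core: former oxazole oxygen bridging C8a and C3, C3 bearing OMe, C4a–H and C4H2 sp3, N=C2 kept; C5 R, other centres as formed) | CCCCCCCC[C@@H]1CCCC23N=C(COCc4ccccc4)C(OC)(O2)CC13 | intermediate
11 | ring-opened hemiketal, (5R)-2-[(benzyloxy)methyl]-3-methoxy-5-octyl-3,4,5,6,7,8-hexahydroquinolin-3-ol | CCCCCCCC[C@@H]1CCCC2=C1CC(O)(OC)C(COCc1ccccc1)=N2 | intermediate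
12 | (5R)-2-[(benzyloxy)methyl]-5-octyl-5,6,7,8-tetrahydroquinolin-3-ol | CCCCCCCC[C@@H]1CCCc2nc(COCc3ccccc3)c(O)cc12 | intermediate
13 | (5R)-2-[(benzyloxy)methyl]-4-iodo-5-octyl-5,6,7,8-tetrahydroquinolin-3-ol | CCCCCCCC[C@@H]1CCCc2nc(COCc3ccccc3)c(O)c(I)c12 | intermediate
14 | (5R)-2-[(benzyloxy)methyl]-4-iodo-3-methoxy-5-octyl-5,6,7,8-tetrahydroquinoline | CCCCCCCC[C@@H]1CCCc2nc(COCc3ccccc3)c(OC)c(I)c12 | intermediate
15 | (5R)-4-(benzyloxy)-2-[(benzyloxy)methyl]-3-methoxy-5-octyl-5,6,7,8-tetrahydroquinoline | CCCCCCCC[C@@H]1CCCc2nc(COCc3ccccc3)c(OC)c(OCc3ccccc3)c12 | intermediate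
16 | (5R)-4-(benzyloxy)-2-[(benzyloxy)methyl]-3-methoxy-5-octyl-5,6,7,8-tetrahydroquinoline 1-oxide | CCCCCCCC[C@@H]1CCCc2c1c(OCc3ccccc3)c(OC)c(COCc3ccccc3)[n+]2[O-] | intermediate
17 | (5R)-1-hydroxy-2-(hydroxymethyl)-3-methoxy-5-octyl-5,6,7,8-tetrahydroquinolin-4(1H)-one | CCCCCCCC[C@@H]1CCCc2c1c(=O)c(OC)c(CO)n2O | intermediate
18 | (5R)-2-(hydroxymethyl)-1,3-dimethoxy-5-octyl-5,6,7,8-tetrahydroquinolin-4(1H)-one | CCCCCCCC[C@@H]1CCCc2c1c(=O)c(OC)c(CO)n2OC | target

**Count**
Total steps: 12. Longest linear sequence: 12 steps (1 to 18).

**Steps most likely to fail**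

Step 6. The cycloaddition to the unactivated alkene may be slower than thermal degradation of the alkoxyoxazole at the temperature required. The fallback sets out from 9: cross-metathesis with acrylic acid (second-generation Hoveyda–Grubbs catalyst, CH2Cl2, 40 °C) would give (2E,4R)-4-{3-[4-(benzyloxymethyl)-5-methoxy-1,3-oxazol-2-yl]propyl}dodec-2-enoic acid F1. Its electron-poor alkene is matched to the electron-rich oxazole and should cycloadd in toluene at about 110 °C, with the carboxyl-bearing carbon bonding to oxazole C5 as the intrinsic regiochemistry also prefers. The adduct should then aromatise by decarboxylation at C4 and loss of methanol, the known decarboxylative Kondrat'eva behaviour of acrylic acids, so the same two bonds are formed and the sequence comes back at 12.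

Step 9. Turnover at the C4 iodide, flanked on both sides, may be slow enough that hydrodeiodination by the alkoxide takes over. The fallback sets out from 14: mCPBA oxidation would give (5R)-2-[(benzyloxy)methyl]-4-iodo-3-methoxy-5-octyl-5,6,7,8-tetrahydroquinoline 1-oxide F2, in which the N-oxide activates C4 for addition–elimination. Sodium benzyloxide (NaH, BnOH, THF, 0 to 50 °C) should then displace iodide by SNAr without any metal catalyst and deliver 16 directly, which makes steps 9 and 10 unnecessary.

Step 12. The ambident anion of the 1-hydroxy-4-pyridone may be methylated partly on the C4 oxygen instead of the N-oxygen. The fallback sets out from 16: methyl trifluoromethanesulfonate (CH2Cl2, 0 °C) would methylate the N-oxide oxygen to (5R)-4-(benzyloxy)-2-[(benzyloxy)methyl]-1,3-dimethoxy-5-octyl-5,6,7,8-tetrahydroquinolin-1-ium trifluoromethanesulfonate F3, fixing the methyl group before any ambident anion exists. BCl3 with pentamethylbenzene (CH2Cl2, −78 °C) would then cleave both benzyl ethers, loss of the C4 O-benzyl group from the pyridinium unveiling the 4-pyridone, and the sequence comes back at the target 18.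

**Further compounds**
F1 | step 6 | (2E,4R)-4-{3-[4-(benzyloxymethyl)-5-methoxy-1,3-oxazol-2-yl]propyl}dodec-2-enoic acid | CCCCCCCC[C@@H](/C=C/C(=O)O)CCCc1nc(COCc2ccccc2)c(OC)o1
F2 | step 9 | (5R)-2-[(benzyloxy)methyl]-4-iodo-3-methoxy-5-octyl-5,6,7,8-tetrahydroquinoline 1-oxide | CCCCCCCC[C@@H]1CCCc2c1c(I)c(OC)c(COCc3ccccc3)[n+]2[O-]
F3 | step 12 | (5R)-4-(benzyloxy)-2-[(benzyloxy)methyl]-1,3-dimethoxy-5-octyl-5,6,7,8-tetrahydroquinolin-1-ium trifluoromethanesulfonate | CCCCCCCC[C@@H]1CCCc2c1c(OCc3ccccc3)c(OC)c(COCc3ccccc3)[n+]2OC.[O-]S(=O)(=O)C(F)(F)F
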